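The readings are simulated for an exercise; the scatter is artificial.

D cannot be spent twice: it takes away at most what was charged, and of the reagents it is the one charged in the smallest amount, the limiting reagent.

| setting | gamma | delta | theta | beta | elm | ash | birch |
|---|---|---|---|---|---|---|---|
| Z | 0.10 M | 0.067 M | 0.15 M | 0.10 M | 0.10 M | 0.10 M | 0.10 M |
| G | 0.13 M | 0.13 M | 0.13 M | 0.065 M | 0.130 M | 0.130 M (fed, over 6.0 min) | 0.130 M |
| D | 0.060 M | 0.060 M | 0.060 M | 0.060 M | 0.0600 M | 0.0600 M | 0.0600 M (fed, over 6.0 min) |
| remark | run made earlier | run made earlier | run made earlier | run made earlier | everything together at the start | all else is in the flask from the start; the feed brings no volume worth counting | all else is in the flask from the start; the feed brings no volume worth counting |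
| time |  |  |  |  | 15 min | 15 min | 15 min |

| run | time / min | X / % | Z / % |
|---|---|---|---|
| gamma | 1.33 | 17 | 73 |
| gamma | 2.50 | 20 | 56 |
| gamma | 4.00 | 28 | 38 |
| gamma | 8.00 | 34 | 12 |
| gamma | 15.0 | 35 | 1 |
| delta | 2.00 | 18 | 63 |
| delta | 4.00 | 26 | 41 |
| delta | 5.00 | 28 | 32 |
| delta | 8.00 | 26 | 15 |
| delta | 10.0 | 24 | 8 |
| theta | 0.833 | 12 | 81 |
| theta | 2.50 | 23 | 56 |
| theta | 4.00 | 31 | 40 |
| theta | 6.00 | 34 | 25 |
| theta | 10.0 | 39 | 6 |
| beta | 2.00 | 17 | 64 |
| beta | 4.00 | 20 | 35 |
| beta | 5.00 | 21 | 30 |
| beta | 8.00 | 22 | 15 |
| beta | 10.0 | 22 | 10 |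

(readings scatter by 1.5 percentage points)

- the best flask by amount of X, in percent of the Z charged; "all alike" if 1.5 percentage points covers them all (elm / ash / birch / all alike)
- amount of X at the end, in percent of the Z charged, elm
- amount of X at the end, in percent of the Z charged, ash
- amount of X at the end, in percent of the Z charged, birch

Suppose one D costs one Z. We then call the free share the fraction of the Z charged that the D charge cannot reach, one minus D over Z, which is 40.0% for elm, ash and birch alike.

The bound from above comes first. At 15.0 min the gamma run, which has elm's recipe, shows Z at 1% and 64.0% that is neither Z nor X, more than D's share of 60.0%. That reading, with its scatter, fits a D charge used up in full, and if it is, X can hold at most the free share of 40.0%. The gamma reading of 35% plus two scatters tightens this to 38.0%.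

The bound from below comes from theta, whose free share is 60.0%. At 10.0 min in theta, counting the Z still there, at 6%, as part of that share, 54.0% of the charge remains of it, and X reads 39%, a ratio of 72.2%. That ratio is itself a reading, so on our free share it gives an estimate and no proof: a rough floor of 28.9%.

Both feeds end at 6.0 min, earlier than 15 min, and the charges match, so we expect the flasks to be alike inside this bracket.

The forecast, inside the bracket, gave 35% for elm, 32% for ash and 34% for birch, and chose elm: “Elm is marginally best”.

The flasks give 31.3% for elm, 30.9% for ash and 31.6% for birch: all alike.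

    D + J → Q (k = 96.0 /M/min)
    Z → J (k = 0.240 /min)
    X ⇌ L (K = 0.220, k = 0.0500 /min)
    G + J ⇌ X (K = 150 /M, k = 100 /M/min)

In birch, Z passed into J with 86% of that turnover done by 7.50 min, and at the end of the feed, 6.00 min, X stood at 37.0% and Q at 31.2%. After that, D, then at 48.0% of its charge, went on turning J into Q, while X slipped to 31.6% by 15.0 min. Left to 150 min, birch, with D at 0%, holds 40.0% as X, L and J, level with its free share of 40.0%. Birch with 0.25 M of Z has a free share of 76.0%, and at 15.0 min, with D at 0%, that share stands as Z 2.73%, X 39.6%, L 8.23% and J 25.4%.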